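The earlier runs and the new flask stem from a simulated flask with constants of no real substance, and the scatter is random.

The vessel is closed, stirred and isothermal, so you can balance the charged L, G and X against each other at any moment.

| flask | L | G | X | remark | time |
|---|---|---|---|---|---|
| beta | 0.16 M | 0.096 M | 4.8 mM | run made earlier |  |
| flask | 0.16 M | 0.0960 M | 3.20 mM |  | 50 min |

- beta (time / min: L / %, D / %, E / %): 0.833: 56.5, 36.4, 8.0; 2.50: 54.5, 30.1, 15.2; 5.00: 54.3, 29.4, 17.8; 8.00: 53.7, 29.6, 16.1; 10.0: 52.9, 29.1, 17.2

(readings scatter by 0.5 percentage points)

- on the list of suspects stand: L + G <-> D + Q; D <-> E; G + X -> J
- the reaction counts as stopped when no species that holds the L changes by six tenths of a point or more over the second half of the time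
- no earlier run changes the charge of X; that part of a forecast is a guess

- which holds at 50 min: what has brought the reaction to rest, or that it has not come to rest (all of L has reacted / forward and back rates have come level / it is still moving / G has run out first)
- share of the L used up at 50 min
- D at 50 min, in percent of the L charged
- E at 50 min, in percent of the L charged

Take the beta run in slow motion. In the first instants L + G gives D and Q fast: at 0.833 min, L already stands at 56.5%, with D at 36.4% and E at 8.0%. In the middle, by 2.50 min, L has moved to 54.5% while D has dropped to 30.1% and E has climbed to 15.2%, so D <-> E is now the step at work. From 5.00 min on, I read the run as level, a judgement, since L slips from 54.3% to 52.9% with a scatter of 0.5 percentage points per reading. The mean of these readings puts L at 53.6%, so the share used, x, is 46.4%, and E over D is 0.580.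

Now suppose that X has taken one G each, which no earlier run tests. Then the G open to L, called g and counted in shares of the L charged, is 57.0%. That leaves unused an amount of G equal to 10.6% of the L charged, so on this supposition L has stopped with G still present, and I take forward and back rates as level.

Each L used takes one G and gives one Q and one D or E. With l the share of L left, the overall equilibrium constant M, x·x/(l·(g − x)), reads 3.77 in beta. Concentrations stand two above and two below, so the charge of L cancels, and I carry M to this flask, taking its temperature as that of beta.

In the flask, g is 58.0%. Solving M for x gives 47.0%, which the ratio divides into D at 29.7% and E at 17.2%.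

The forecast gives forward and back rates have come level, with 47% of L used, D at 29.7% and E at 17.2%, on this ground: “So L + G <-> D + Q has reached equilibrium.”

The flask gives forward and back rates have come level, with 47.0% of L used, D at 29.9% and E at 17.1%.

    L + G ⇌ D + Q (K = 2.40, k = 0.480 /M/s)
    D ⇌ E (K = 0.570, k = 0.00680 /s)
    G + X → J (k = 5.50 /M/s)

In the flask at 50.0 min, X stands at 0% of its charge and J at 0.00320 M, as the reckoning supposed. Now take a neighbour flask, charged with 0.040 M of L, its other charges and time as in the flask. Its g is 232%, so G open to L is more than the L charged. The same M gives x = 86.4%, and the same ratio puts D at 54.7%. The neighbour gives 86.4% of L used and D at 55.0%.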